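The earlier runs and the new flask come from a simulation with constants of no real substance; the scatter is artificial.

**Two ratios.** Monday's charge over Friday's is 2.21, and Friday's slope of product in percent per hour over Monday's is 2.16. The two ratios match, so both runs make about the same amount per hour: a zero-order stretch in the charge. Friday's line needs 36.4 h per whole charge, Monday's 78.8 h. Scaled by charge, they give 53.0 h for the new flask. This is what we carry, the clearing time: the hours the straight line of product takes to cover one whole charge.

in all of them: gas 30 mM (held)
- Friday's: solid substrate 0.034 M; run made earlier
- Monday's: solid substrate 0.075 M; run made earlier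
- flask: solid substrate 0.050 M; time 2.0 d

- Friday's (time / h: product / %, solid substrate / %): 2.50: 0.8, 89.8; 8.00: 13.2, 77.3; 15.0: 32.2, 57.1; 20.0: 43.6, 46.1; 30.0: 73.6, 18.0; 40.0: 98.5, 0; 50.0: 101.5, 0.7
- Monday's (time / h: product / %, solid substrate / %): 2.50: 0, 96.2; 8.00: 5.5, 90.5; 15.0: 13.1, 81.1; 20.0: 20.8, 74.8; 30.0: 32.0, 63.4; 40.0: 45.9, 49.4; 50.0: 58.8, 37.4

(readings scatter by 1 percentage point)

- given per volume of solution although it is solid: solid substrate
- the analysis behind the earlier runs scatters by 1 percentage point, standard deviation
- at the start none of the gas is in solution
- at the start none of the solid substrate is in solution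

- amount of product in percent of the solid substrate charged, at 10 h, 25 h and 2.0 d

**First hours.** Neither gas nor solid starts in solution. On Friday, solid already reads 89.8% at 2.50 h with product at 0.8%. Traced back, the two product lines reach zero after a lag of 3.43 h on average.

**The middle.** Product plus solid substrate falls short of the charge by 10.3% at 20.0 h on Friday and by 4.60% at 30.0 h on Monday. These are single readings with their scatter, and their ratio, 2.24, reads close to that of the charges, so we read about the same amount held in solution in both runs, which would be 6.95% of the new flask's charge.

**The end.** Solid should vanish after the lag plus the clearing time, shortened by that held share. For Friday's run this gives 36.1 h, and Friday's solid substrate reads 0% at 40.0 h. For the new flask it gives 52.8 h, later than the last asked time, and the first asked time comes after the lag, so we place the asked times on the line. We reckon 12.4%, 40.7% and 84.0%.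

**The forecast.** It gives 12.5%, 41% and 85%, holding that “the absolute rate is the same in both runs”, and its last value stands above ours.

**The flask.** It gives 12.8%, 40.3% and 82.5%.

    gas ⇌ partner, rate k1*(csat - [partner]) (kL = 1.20 × 10⁻⁴ /s)
    partner + intermediate → product (k = 0.00930 /M/s)
    starting material → intermediate (k = 1.10 × 10⁻⁴ /s)
    solid substrate ⇌ starting material, rate k4*(cs4 - [starting material]) while solid is left; crystals form when [starting material] > cs4 (solubility = 9.80 mM, k = 3.40 × 10⁻⁵ /s)

**Two clocks.** Between 25 h and 2.0 d the flask's product climbs with a clearing time of 54.5 h, which is 31.1 times the half-life of starting material by its path to intermediate alone, 1.75 h, and the half-life of intermediate on its step to product at 2.00 d is shorter still, 0.74 h. In the flask, starting material stands at 4.63% at 1.00 d and 4.63% at 2.00 d, intermediate at 1.96% and 1.96%, while solid substrate falls from 54.9% to 10.9%.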